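The plan rests on one disconnection, the C4–C4a bond of the quinone ring. In that ring C1, C2 and C4 are oxygenated, which maps onto a 3-methoxycyclobutenedione attached through its ketone-like carbonyl to C8a, and in ring B (benzyl on C6, methyl on C7, aryl on C8) C4a is the sole unsubstituted carbon next to C8a. Heating the hydroxycyclobutenone precursor should therefore unravel the four-membered ring into a vinylketene that can only close on C4a, creating the complete oxygenated ring at the hydroquinone level in a single operation. The precursor is a 4-aryl-4-hydroxy-3-methoxycyclobutenone whose aryl group is the fully substituted ring B, both phenols being masked as MOM ethers.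

Key step: step 10

Remark: Ar stands for 3-methoxy-4-(methoxymethoxy)phenyl throughout; naphthoquinone numbering is used (C1 is bonded to C8a and lies peri to the C8 aryl group); the target has no stereocentre, and the few chiral compounds on the way are racemic (one enantiomer drawn) and lose their stereocentres before the end.

Step 1
Reactants: 1 2-bromo-3-methylaniline
Product: 2 2-bromo-4-iodo-3-methylaniline
Conditions: NIS (1.0 equiv), DMF, 0 → 20 °C, dark
Reagents that add atoms: N-iodosuccinimide, O=C1CCC(=O)N1I
Why: Electrophilic aromatic iodination, in which the amino group directs to its para position (one ortho position is blocked by bromine and the other is less favoured), so a single iodination para to nitrogen is expected.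

Step 2
Reactants: 3 vanillyl alcohol
Product: 4 [3-methoxy-4-(methoxymethoxy)phenyl]methanol
Conditions: MOMCl (1.05 equiv), K2CO3, acetone, 0 → 20 °C
Reagents that add atoms: chloromethyl methyl ether (MOMCl), COCCl
Why: Williamson-type O-alkylation, in which K2CO3 deprotonates only the phenol (far more acidic than the benzylic alcohol), so one equivalent of MOMCl should cap the phenoxide selectively.

Step 3
Reactants: 4 [3-methoxy-4-(methoxymethoxy)phenyl]methanol
Product: 5 4-(chloromethyl)-2-methoxy-1-(methoxymethoxy)benzene
Conditions: MsCl, Et3N, CH2Cl2, 0 → 20 °C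
Reagents that add atoms: methanesulfonyl chloride (chlorine source), CS(=O)(=O)Cl
Why: Sulfonylation followed by in situ nucleophilic substitution, the electron-rich benzylic mesylate being displaced by the chloride released from MsCl while the amine base keeps the medium non-acidic for the MOM acetal.

Step 4
Reactants: 5 4-(chloromethyl)-2-methoxy-1-(methoxymethoxy)benzene; 2 2-bromo-4-iodo-3-methylaniline
Product: 7 2-bromo-4-(ArCH2)-3-methylaniline, via benzylzinc chloride 6 (not isolated)
Conditions: 5, zinc dust, LiCl, THF, 25 °C; then 2, Pd(PPh3)4 (3 mol %), THF, 25 → 50 °C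
Reagents that add atoms: none
Why: LiCl-promoted zinc insertion into the benzylic chloride followed by Negishi cross-coupling, in which oxidative addition of zerovalent palladium to the carbon–iodine bond of 2 is far faster than to the doubly ortho-flanked carbon–bromine bond and the benzylzinc halide tolerates the free NH2 group.

Step 5
Reactants: 8 2-methoxy-4-(4,4,5,5-tetramethyl-1,3,2-dioxaborolan-2-yl)phenol
Product: 9 2-Ar-4,4,5,5-tetramethyl-1,3,2-dioxaborolane
Conditions: MOMCl, K2CO3, acetone, 0 → 20 °C
Reagents that add atoms: chloromethyl methyl ether (MOMCl), COCCl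
Why: Williamson-type O-alkylation of the phenol with MOMCl, the pinacol boronate being inert to K2CO3 in dry acetone.

Step 6
Reactants: 7 2-bromo-4-(ArCH2)-3-methylaniline; 9 2-Ar-4,4,5,5-tetramethyl-1,3,2-dioxaborolane
Product: 10 2-Ar-4-(ArCH2)-3-methylaniline
Conditions: Pd(OAc)2 (5 mol %), SPhos (10 mol %), K3PO4, toluene/H2O (10:1), 100 °C
Reagents that add atoms: none
Why: Suzuki–Miyaura coupling, for which the SPhos-ligated palladium catalyst is suited to a bromide flanked by NH2 and CH3, unprotected ortho-bromoanilines being competent partners and MOM ethers being stable to aqueous K3PO4.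

Step 7
Reactants: 10 2-Ar-4-(ArCH2)-3-methylaniline
Product: 11 1-iodo-2-Ar-4-(ArCH2)-3-methylbenzene
Conditions: p-TsOH·H2O (1.2 equiv), t-BuONO, MeCN, 0 °C, 10 min; then KI (aq), 0 → 20 °C
Reagents that add atoms: potassium iodide (KI), [K+].[I-]
Why: Sandmeyer-type diazotization–iodination (iodide needs no copper), in which the nitrite ester and one equivalent of sulfonic acid form the diazonium tosylate that iodide reduces and captures, the brief stoichiometric exposure to acid in acetonitrile being expected to spare the MOM ethers.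

Step 8
Reactants: 12 dimethyl squarate
Product: 14 3-methoxycyclobut-3-ene-1,2-dione, via 4-hydroxy-2,3-dimethoxycyclobut-2-en-1-one 13 (not isolated)
Conditions: LiAlH(O-t-Bu)3 (1.1 equiv), THF, −78 °C; dilute HCl work-up; then 12 M HCl (cat.), CH2Cl2, 20 °C
Reagents that add atoms: none
Why: Hydride 1,2-addition by the bulky LiAlH(O-t-Bu)3 stops after one carbonyl because the adduct retains only a deactivated vinylogous ester, and acid then ionizes the carbinol to an oxygen-stabilized allyl cation that takes up water at C2 and loses methanol, a reduction–hydrolysis sequence established for dialkyl squarates.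

Step 9
Reactants: 11 1-iodo-2-Ar-4-(ArCH2)-3-methylbenzene; 14 3-methoxycyclobut-3-ene-1,2-dione
Product: 16 4-[2-Ar-4-(ArCH2)-3-methylphenyl]-4-hydroxy-3-methoxycyclobut-2-en-1-one (racemic), via aryllithium 15 (not isolated)
Conditions: 11, t-BuLi (2.05 equiv), THF, −78 °C, 10 min; cannulate into 14 (1.3 equiv), THF, −78 °C; NH4Cl (aq) at −78 °C
Reagents that add atoms: none
Why: Iodine–lithium exchange followed by 1,2-addition of the aryllithium to the more electrophilic, ketone-like carbonyl C2 of 14 (the one bonded to the methoxy-bearing carbon, the other carbonyl being deactivated as a vinylogous ester), as known for organolithium additions to alkyl semisquarates; the new carbinol stereocentre forms as a racemate and needs no control because it becomes sp2 in step 10.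

Step 10
Reactants: 16 4-[2-Ar-4-(ArCH2)-3-methylphenyl]-4-hydroxy-3-methoxycyclobut-2-en-1-one
Product: 19 2-methoxy-7-methyl-8-Ar-6-(ArCH2)naphthalene-1,4-diol, via (Z)-dienylketene 17 (not isolated), via 4a-H dienone 18 (not isolated)
Conditions: degassed p-xylene (0.02 M), 138 °C, argon, 1–2 h; crude product kept under argon
Reagents that add atoms: none
Why: This is a Moore-type rearrangement: thermal conrotatory 4π opening of the C1–C4 bond of the cyclobutenone, with the donor hydroxyl turning outward and the aryl group inward, should give (Z)-dienylketene 17. A 6π electrocyclization then joins the ketene carbon to C4a of ring B (six-membered ring closure onto the arene, forming C4–C4a) to give 4a-H dienone 18, and two proton shifts aromatize it to naphthalene-1,4-diol 19. The closest known reaction type is the thermal ring expansion of 4-aryl-4-hydroxycyclobutenones to 1,4-naphthalenediols and naphthoquinones. No stereocentre survives, since the carbinol carbon of 16 becomes sp2 and the transient C4a centre of 18 is erased on tautomerization. The step needs site selectivity of closure and the correct placement of OMe: the former is secured because C4a is the only hydrogen-bearing ortho carbon (closure at the aryl-bearing C8 could not aromatize), the latter because step 9 already set OMe next to the carbinol carbon, so that it ends on C2 beside the C1 oxygen, while outward rotation of the hydroxyl is the electronically preferred torquoselectivity.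

Step 11
Reactants: 19 2-methoxy-7-methyl-8-Ar-6-(ArCH2)naphthalene-1,4-diol
Product: 20 2-methoxy-7-methyl-8-Ar-6-(ArCH2)naphthalene-1,4-dione
Conditions: Ag2O (2.5 equiv), Na2SO4, Et2O/CH2Cl2, 20 °C
Reagents that add atoms: none
Why: Two-electron oxidation of the electron-rich 1,4-diol to the 1,4-quinone by Ag2O, a mild oxidant that leaves MOM ethers, aryl methyl ethers and the diarylmethane untouched.

Step 12
Reactants: 20 2-methoxy-7-methyl-8-Ar-6-(ArCH2)naphthalene-1,4-dione
Product: 21 larreantin
Conditions: HCl (1.25 M in MeOH), MeOH/CH2Cl2, 20 → 40 °C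
Reagents that add atoms: none
Why: Acid-catalysed acetal cleavage (transacetalization of both MOM ethers to dimethoxymethane in methanol), under which the quinone and the aryl methyl ethers are stable and any exchange of the vinylogous methyl ester at C2 with methanol is degenerate.

Compound list
1 | 2-bromo-3-methylaniline | Cc1cccc(N)c1Br | starting material
2 | 2-bromo-4-iodo-3-methylaniline | Cc1c(I)ccc(N)c1Br | intermediate
3 | vanillyl alcohol (4-(hydroxymethyl)-2-methoxyphenol) | COc1cc(CO)ccc1O | starting material
4 | [3-methoxy-4-(methoxymethoxy)phenyl]methanol | COCOc1ccc(CO)cc1OC | intermediate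
5 | 4-(chloromethyl)-2-methoxy-1-(methoxymethoxy)benzene | COCOc1ccc(CCl)cc1OC | intermediate
6 | [3-methoxy-4-(methoxymethoxy)benzyl]zinc chloride | COCOc1ccc(C[Zn]Cl)cc1OC | intermediate (not isolated)
7 | 2-bromo-4-{[3-methoxy-4-(methoxymethoxy)phenyl]methyl}-3-methylaniline | Cc1c(Cc2ccc(OCOC)c(OC)c2)ccc(N)c1Br | intermediate
8 | 2-methoxy-4-(4,4,5,5-tetramethyl-1,3,2-dioxaborolan-2-yl)phenol | COc1cc(B2OC(C)(C)C(C)(C)O2)ccc1O | starting material
9 | 2-[3-methoxy-4-(methoxymethoxy)phenyl]-4,4,5,5-tetramethyl-1,3,2-dioxaborolane | COCOc1ccc(B2OC(C)(C)C(C)(C)O2)cc1OC | intermediate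
10 | 2-[3-methoxy-4-(methoxymethoxy)phenyl]-4-{[3-methoxy-4-(methoxymethoxy)phenyl]methyl}-3-methylaniline | Cc1c(Cc2ccc(OCOC)c(OC)c2)ccc(N)c1-c1ccc(OCOC)c(OC)c1 | intermediate
11 | 1-iodo-2-[3-methoxy-4-(methoxymethoxy)phenyl]-4-{[3-methoxy-4-(methoxymethoxy)phenyl]methyl}-3-methylbenzene | Cc1c(Cc2ccc(OCOC)c(OC)c2)ccc(I)c1-c1ccc(OCOC)c(OC)c1 | intermediate
12 | dimethyl squarate (3,4-dimethoxycyclobut-3-ene-1,2-dione) | COC1=C(OC)C(=O)C1=O | starting material
13 | 4-hydroxy-2,3-dimethoxycyclobut-2-en-1-one (racemic, one enantiomer drawn) | COC1=C(OC)C(=O)[C@@H]1O | intermediate (not isolated)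
14 | 3-methoxycyclobut-3-ene-1,2-dione (methyl semisquarate) | COC1=CC(=O)C1=O | intermediate
15 | aryllithium from 11 (lithium in place of iodine) | [Li]c1ccc(Cc2ccc(OCOC)c(OC)c2)c(C)c1-c1ccc(OCOC)c(OC)c1 | intermediate (not isolated)
16 | 4-hydroxy-3-methoxy-4-[2-Ar-4-(ArCH2)-3-methylphenyl]cyclobut-2-en-1-one (racemic, one enantiomer drawn) | O=C1C=C(OC)[C@@]1(O)c1ccc(Cc2ccc(OCOC)c(OC)c2)c(C)c1-c1ccc(OCOC)c(OC)c1 | intermediate
17 | (Z)-4-aryl-4-hydroxy-3-methoxybuta-1,3-dien-1-one (dienylketene, aryl cis to the ketene arm) | O=C=C/C(OC)=C(/O)c1ccc(Cc2ccc(OCOC)c(OC)c2)c(C)c1-c1ccc(OCOC)c(OC)c1 | intermediate (not isolated)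
18 | 4-hydroxy-3-methoxy-8a-H naphthalen-1-one tautomer of 19 (the sp3 carbon is C4a in route numbering; racemic, one enantiomer drawn) | COC1=CC(=O)[C@@H]2C=C(Cc3ccc(OCOC)c(OC)c3)C(C)=C(c3ccc(OCOC)c(OC)c3)C2=C1O | intermediate (not isolated)
19 | 2-methoxy-7-methyl-8-Ar-6-(ArCH2)naphthalene-1,4-diol (bis-MOM larreantin hydroquinone) | COc1cc(O)c2cc(Cc3ccc(OCOC)c(OC)c3)c(C)c(-c3ccc(OCOC)c(OC)c3)c2c1O | intermediate
20 | 2-methoxy-7-methyl-8-Ar-6-(ArCH2)naphthalene-1,4-dione (bis-MOM larreantin) | COC1=CC(=O)c2cc(Cc3ccc(OCOC)c(OC)c3)c(C)c(-c3ccc(OCOC)c(OC)c3)c2C1=O | intermediate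
21 | larreantin, 8-(4-hydroxy-3-methoxyphenyl)-6-[(4-hydroxy-3-methoxyphenyl)methyl]-2-methoxy-7-methylnaphthalene-1,4-dione | COC1=CC(=O)c2cc(Cc3ccc(O)c(OC)c3)c(C)c(-c3ccc(O)c(OC)c3)c2C1=O | target

Total step count: 12.
Longest linear sequence: 9 steps (steps 2, 3, 4, 6, 7, 9, 10, 11 and 12, from vanillyl alcohol 3).

Steps most likely to fail

Step 10 (key step). The vinylketene may be consumed before it closes. Addition of the free hydroxyl to the ketene (lactone formation) or oligomerization can compete if crowding between the C8 aryl group and the emerging C1 oxygen slows the ring closure. The fallback sets out from 16 and changes the substrate class. The tertiary hydroxyl would be capped (TMSCl, imidazole, DMF, 0 °C) to give 3-methoxy-4-[2-Ar-4-(ArCH2)-3-methylphenyl]-4-(trimethylsilyloxy)cyclobut-2-en-1-one F1. Thermolysis in p-xylene should then give 2-methoxy-7-methyl-8-Ar-6-(ArCH2)-1-(trimethylsilyloxy)naphthalen-4-ol F2. In this variant the ketene cannot be intercepted internally and the product is no longer air-sensitive. Methanolysis of the silyl ether (K2CO3, MeOH) and Ag2O oxidation in the same flask would return the route to quinone 20.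

Step 7. The diazonium group is generated ortho to an electron-rich aryl ring. Intramolecular azo coupling onto that ring, hydrodediazoniation or acid-induced loss of a MOM group could therefore compete with iodide capture. The fallback installs the aryl group last and sets out from bromoaniline 7. The same diazotization–iodination, now without a neighbouring aryl ring, would give 2-bromo-1-iodo-4-(ArCH2)-3-methylbenzene F3. Selective iodine–magnesium exchange (i-PrMgCl·LiCl, THF, −40 °C, where the ortho-bromo arylmagnesium should not collapse to an aryne) and addition to 14 at −78 °C would give 4-[2-bromo-4-(ArCH2)-3-methylphenyl]-4-hydroxy-3-methoxycyclobut-2-en-1-one F4. The same thermal ring expansion should give 8-bromo-2-methoxy-7-methyl-6-(ArCH2)naphthalene-1,4-diol F5, and Ag2O should give 8-bromo-2-methoxy-7-methyl-6-(ArCH2)naphthalene-1,4-dione F6. Suzuki–Miyaura coupling of that bromide with boronate 9 (Pd(OAc)2, SPhos, anhydrous K3PO4, toluene, 80 °C) would rejoin the route at quinone 20.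

Step 9. Instead of 1,2-addition at the ketone-like carbonyl, the hindered aryllithium may attack the methoxy-bearing carbon (addition–elimination), add in conjugate fashion at the unsubstituted ring carbon, or simply be protonated. The moisture-sensitive methyl ester 14 may also be lost on handling. The fallback uses a bulkier, more robust alkoxy group that is exchanged at the end, and sets out from iodide 11. Aryllithium 15 would be added to 3-isopropoxycyclobut-3-ene-1,2-dione F7, made from commercial diisopropyl squarate by the reduction–hydrolysis of step 8. Its isopropoxy group shields the alkoxy-bearing carbon, and the adduct would be 4-[2-Ar-4-(ArCH2)-3-methylphenyl]-4-hydroxy-3-isopropoxycyclobut-2-en-1-one F8. Thermolysis should give 2-isopropoxy-7-methyl-8-Ar-6-(ArCH2)naphthalene-1,4-diol F9, and Ag2O should give 2-isopropoxy-7-methyl-8-Ar-6-(ArCH2)naphthalene-1,4-dione F10. HCl in methanol at 60 °C would then remove both MOM groups and exchange the vinylogous isopropyl ester for the methyl ester by acid-catalysed addition–elimination at C2, arriving at larreantin 21.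

Further compounds
F1 | step 10 | 3-methoxy-4-[2-Ar-4-(ArCH2)-3-methylphenyl]-4-(trimethylsilyloxy)cyclobut-2-en-1-one (racemic, one enantiomer drawn) | O=C1C=C(OC)[C@@]1(O[Si](C)(C)C)c1ccc(Cc2ccc(OCOC)c(OC)c2)c(C)c1-c1ccc(OCOC)c(OC)c1
F2 | step 10 | 2-methoxy-7-methyl-8-Ar-6-(ArCH2)-1-(trimethylsilyloxy)naphthalen-4-ol (route numbering) | COc1cc(O)c2cc(Cc3ccc(OCOC)c(OC)c3)c(C)c(-c3ccc(OCOC)c(OC)c3)c2c1O[Si](C)(C)C
F3 | step 7 | 2-bromo-1-iodo-4-(ArCH2)-3-methylbenzene | Cc1c(Cc2ccc(OCOC)c(OC)c2)ccc(I)c1Br
F4 | step 7 | 4-[2-bromo-4-(ArCH2)-3-methylphenyl]-4-hydroxy-3-methoxycyclobut-2-en-1-one (racemic, one enantiomer drawn) | O=C1C=C(OC)[C@@]1(O)c1ccc(Cc2ccc(OCOC)c(OC)c2)c(C)c1Br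
F5 | step 7 | 8-bromo-2-methoxy-7-methyl-6-(ArCH2)naphthalene-1,4-diol | COc1cc(O)c2cc(Cc3ccc(OCOC)c(OC)c3)c(C)c(Br)c2c1O
F6 | step 7 | 8-bromo-2-methoxy-7-methyl-6-(ArCH2)naphthalene-1,4-dione | COC1=CC(=O)c2cc(Cc3ccc(OCOC)c(OC)c3)c(C)c(Br)c2C1=O
F7 | step 9 | 3-isopropoxycyclobut-3-ene-1,2-dione | CC(C)OC1=CC(=O)C1=O
F8 | step 9 | 4-[2-Ar-4-(ArCH2)-3-methylphenyl]-4-hydroxy-3-isopropoxycyclobut-2-en-1-one (racemic, one enantiomer drawn) | O=C1C=C(OC(C)C)[C@@]1(O)c1ccc(Cc2ccc(OCOC)c(OC)c2)c(C)c1-c1ccc(OCOC)c(OC)c1
F9 | step 9 | 2-isopropoxy-7-methyl-8-Ar-6-(ArCH2)naphthalene-1,4-diol | CC(C)Oc1cc(O)c2cc(Cc3ccc(OCOC)c(OC)c3)c(C)c(-c3ccc(OCOC)c(OC)c3)c2c1O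
F10 | step 9 | 2-isopropoxy-7-methyl-8-Ar-6-(ArCH2)naphthalene-1,4-dione | CC(C)OC1=CC(=O)c2cc(Cc3ccc(OCOC)c(OC)c3)c(C)c(-c3ccc(OCOC)c(OC)c3)c2C1=O
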